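With the target numbered as a 1H-isochromene, ring A (C4a, C5, C6, C7, C8, C8a) is a 2,3-disubstituted cyclohex-2-enone: its saturated arc C5–C6–C7–C8 maps onto a four-membered ketone and the C4a=C8a double bond onto an alkyne. The route rests on cutting C8–C8a and C4a–C5. A nickel-catalysed insertion of one triple bond of a silyl-capped 1,3-diyne into the C8–C5 bond of a cyclobutanone closes ring A in one operation and delivers C1 plus an alkynyl handle at C4a for the pyran ring. The precursor is a (2R,3S)-2-aroyloxy-2-methyl-3-silyloxycyclobutanone, made by ketene–enol ether [2+2] cycloaddition, which already holds both stereocentres and the complete ester.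

Key step: step 10

Abbreviations: TBS = tert-butyldimethylsilyl; ArCO = 4-(TBS-oxy)-2-methoxy-6-methylbenzoyl; Ar'CO = 4-hydroxy-2-methoxy-6-methylbenzoyl; ring B = the pyran ring.
Remark on the chemistry: the target's descriptors correspond to (6S,7R), with the C6 hydroxyl trans to the C7 ester oxygen and an E propenyl group, so the cyclobutanone needed has its silyloxy group trans to the aroyloxy group.
Assumption: compounds 1, 5, 8, 13 and 19 are purchased.

Step 1
Reactants: 1 2,4-dihydroxy-6-methylbenzaldehyde
Product: 2 4-(TBS-oxy)-2-hydroxy-6-methylbenzaldehyde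
Conditions: TBSCl (1.05 equiv), imidazole, CH2Cl2/DMF, 0 °C
Reagents that add atoms: tert-butyldimethylsilyl chloride, CC(C)(C)[Si](C)(C)Cl
Why: Chemoselective O-silylation, because the 2-hydroxyl is hydrogen-bonded to the ortho formyl group and more hindered, so one equivalent of silyl chloride should react only at the 4-hydroxyl.

Step 2
Reactants: 2 4-(TBS-oxy)-2-hydroxy-6-methylbenzaldehyde
Product: 3 4-(TBS-oxy)-2-methoxy-6-methylbenzaldehyde
Conditions: MeOH, PPh3, DIAD, THF, 0 °C → rt
Reagents that add atoms: methanol, CO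
Why: Mitsunobu etherification of the remaining chelated, acidic phenol with methanol is neutral, so the base-labile silyl ether para to the formyl group is kept.

Step 3
Reactants: 3 4-(TBS-oxy)-2-methoxy-6-methylbenzaldehyde
Product: 4 4-(TBS-oxy)-2-methoxy-6-methylbenzoic acid
Conditions: NaClO2, NaH2PO4, 2-methyl-2-butene, t-BuOH/H2O, rt
Reagents that add atoms: sodium chlorite, [Na+].[O-]Cl=O
Why: Pinnick oxidation of the hindered aryl aldehyde runs near pH 4, where the aryl silyl ether is stable, while 2-methyl-2-butene removes HOCl before it can chlorinate the electron-rich ring.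

Step 4
Reactants: 4 4-(TBS-oxy)-2-methoxy-6-methylbenzoic acid; 5 benzyl (S)-lactate
Product: 6 benzyl (2R)-2-(ArCO-oxy)propanoate
Conditions: PPh3, DIAD, THF, 0 °C → rt
Reagents that add atoms: none
Why: Mitsunobu esterification uses the di-ortho-substituted acid as the nucleophile on the activated lactate carbinol carbon (inversion to R), so the hindered carboxyl needs no acyl activation, and the configuration of this centre is irrelevant because it becomes sp2 in step 6.

Step 5
Reactants: 6 benzyl (2R)-2-(ArCO-oxy)propanoate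
Product: 7 (2R)-2-(ArCO-oxy)propanoic acid
Conditions: H2 (1 atm), Pd/C (palladium on carbon), EtOAc, rt
Reagents that add atoms: none
Why: Hydrogenolysis of the benzyl ester frees the acid without touching the aryl ester, the aryl silyl ether or the arene.

Step 6
Reactants: 7 (2R)-2-(ArCO-oxy)propanoic acid; 8 tert-butyldimethyl(vinyloxy)silane
Product: 11 2-(ArCO-oxy)-2-methyl-3-(TBS-oxy)cyclobutan-1-one as a mixture of stereoisomers, via acid chloride 9 (not isolated), via aroyloxy(methyl)ketene 10 (not isolated)
Conditions: (COCl)2, cat. DMF, CH2Cl2, 0 °C → rt, evaporate; then slow addition to 8 (5 equiv), Et3N, toluene, 60 °C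
Reagents that add atoms: none
Why: Dehydrochlorination of the acid chloride gives the ketene, which undergoes a thermal ketene–enol ether [2+2] cycloaddition in which its carbonyl carbon bonds to the nucleophilic CH2 terminus of 8, so the silyloxy carbon ends up next to the quaternary carbon; both new stereocentres form without absolute control and with an unreliable cis/trans preference, which step 7 corrects, and slow addition into excess 8 suppresses ketene dimerisation.

Step 7
Reactants: 11 2-(ArCO-oxy)-2-methyl-3-(TBS-oxy)cyclobutan-1-one, stereoisomer mixture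
Product: 12 (2R,3S)-2-(ArCO-oxy)-2-methyl-3-(TBS-oxy)cyclobutan-1-one (silyloxy trans to aroyloxy)
Conditions: silica gel chromatography (cis/trans separation); then preparative chiral-phase SFC (amylose tris(3,5-dimethylphenylcarbamate) phase, CO2/i-PrOH)
Reagents that add atoms: none
Why: The cis and trans racemates are diastereomers and should separate on silica, and the trans racemate is then resolved by chromatography on a polysaccharide chiral stationary phase, with the (2R,3S) assignment to be secured by anomalous-dispersion X-ray analysis or VCD before the material is carried on.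

Step 8
Reactants: 13 1,4-bis(trimethylsilyl)buta-1,3-diyne
Product: 15 5-(trimethylsilyl)penta-2,4-diyn-1-ol, via lithium diynide 14 (not isolated)
Conditions: MeLi·LiBr (1.0 equiv), THF, rt; then (CH2O)n, −78 °C → rt; aq. NH4Cl
Reagents that add atoms: paraformaldehyde (reacts as formaldehyde), C=O
Why: Methyllithium cleaves one Si–C(sp) bond (the resulting monoacetylide resists a second cleavage) and the lithium acetylide adds 1,2 to formaldehyde to give the propargylic alcohol.

Step 9
Reactants: 15 5-(trimethylsilyl)penta-2,4-diyn-1-ol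
Product: 16 5-(TBS-oxy)-1-(trimethylsilyl)penta-1,3-diyne
Conditions: TBSCl, imidazole, CH2Cl2, 0 °C → rt
Reagents that add atoms: tert-butyldimethylsilyl chloride, CC(C)(C)[Si](C)(C)Cl
Why: Standard silylation of a primary alcohol, to which the C-silyl alkyne cap is inert.

Step 10
Reactants: 12 (2R,3S)-2-(ArCO-oxy)-2-methyl-3-(TBS-oxy)cyclobutan-1-one; 16 5-(TBS-oxy)-1-(trimethylsilyl)penta-1,3-diyne
Product: 17 (1R,6S)-6-(TBS-oxy)-3-[(TBS-oxy)methyl]-1-methyl-2-oxo-4-[(trimethylsilyl)ethynyl]cyclohex-3-en-1-yl 4-(TBS-oxy)-2-methoxy-6-methylbenzoate (ring A enone; CH2OTBS on C8a, silylethynyl on C4a)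
Conditions: Ni(cod)2 (10 mol%), PCy3 (20 mol%), toluene, 90 °C, 16 (2 equiv) added by syringe pump
Reagents that add atoms: none
Why: Zerovalent nickel ligated by PCy3 couples the strained carbonyl of 12 with the inner triple bond of 16 by oxidative cyclisation to an oxanickelacyclopentene (C8–C8a bond), release of four-ring strain then drives β-carbon elimination of the C8–C5 bond to a seven-membered nickelacycle, and C(sp3)–C(sp2) reductive elimination forms C5–C4a and returns the catalyst. The closest known reaction type is the nickel-catalysed intermolecular insertion of internal alkynes into cyclobutanones, a formal [4+2] giving cyclohex-2-enones; the α-quaternary ketone and the conjugated diyne are new substrates for it, not a new reaction. Ring A is closed as a two-carbon ring expansion of the four-membered ring, the ring-closing event being the reductive elimination from the seven-membered metallacycle. No stereocentre is formed: C6 and C7 lie outside the bonds made and broken and keep the configuration resolved in step 7. The step needs (a) C8 to bond to the CH2OTBS-bearing alkyne carbon, secured because the alkynyl substituent stabilises nickel on its own carbon (η3-propargyl type) while the SiMe3 cap shields the outer triple bond, (b) migration of C8–C5 and not C8–C7, secured because a primary alkyl–nickel bond forms far more easily than a tertiary, oxygen-substituted one, and (c) reductive elimination before β-silyloxy or β-hydride loss at C6, favoured by the bulky electron-rich phosphine and the poor leaving ability of a silyloxy group.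

Step 11
Reactants: 17 ring A enone with silylethynyl group and aryl silyl ether
Product: 18 (1R,6S)-6-(TBS-oxy)-3-[(TBS-oxy)methyl]-4-ethynyl-1-methyl-2-oxocyclohex-3-en-1-yl 4-hydroxy-2-methoxy-6-methylbenzoate
Conditions: K2CO3 (1.5 equiv), MeOH/THF, 0 °C
Reagents that add atoms: none
Why: Base-catalysed methanolysis cleaves the two most labile silicon bonds, the C(sp)–SiMe3 bond and the aryl O–Si bond para to the ester carbonyl, while the alkyl TBS ethers and the hindered aryl ester survive at 0 °C and C7, having no α-hydrogen, cannot epimerise.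

Step 12
Reactants: 18 terminal alkyne; 19 (E)-1-bromoprop-1-ene
Product: 20 (1R,6S)-6-(TBS-oxy)-3-[(TBS-oxy)methyl]-1-methyl-2-oxo-4-[(3E)-pent-3-en-1-yn-1-yl]cyclohex-3-en-1-yl 4-hydroxy-2-methoxy-6-methylbenzoate
Conditions: Pd(PPh3)4 (5 mol%), CuI (10 mol%), Et3N, THF, rt, degassed, 19 (3 equiv)
Reagents that add atoms: none
Why: Sonogashira coupling of the terminal alkyne with the alkenyl bromide keeps the E geometry, tolerates the free phenol, and uses a tertiary amine that cannot add to the electron-poor enynone, while the still-silylated C1 oxygen cannot cyclise prematurely.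

Step 13
Reactants: 20 dienyne bis(silyl ether)
Product: 21 (1R,6S)-6-hydroxy-3-(hydroxymethyl)-1-methyl-2-oxo-4-[(3E)-pent-3-en-1-yn-1-yl]cyclohex-3-en-1-yl 4-hydroxy-2-methoxy-6-methylbenzoate
Conditions: HF·pyridine (excess), pyridine, THF, 0 °C → rt
Reagents that add atoms: none
Why: Fluoride-assisted cleavage of both alkyl silyl ethers in a buffered acidic medium avoids the basic conditions that could cause acyl migration from the tertiary to the neighbouring secondary oxygen or vinylogous β-elimination.

Step 14
Reactants: 21 triol dienyne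
Product: 22 (6S,7R)-6-hydroxy-7-methyl-8-oxo-3-[(1E)-prop-1-en-1-yl]-5,6,7,8-tetrahydro-1H-isochromen-7-yl 4-hydroxy-2-methoxy-6-methylbenzoate (target)
Conditions: Ph3PAuNTf2 (5 mol%), CH2Cl2/THF, rt
Reagents that add atoms: none
Why: Monovalent gold activates the triple bond as a π-acid and the C1 hydroxyl adds anti at C3 in a 6-endo-dig hydroalkoxylation followed by protodeauration, closing ring B; C3 is favoured over C4 (5-exo) because it is the δ-position of the ynenone and its positive charge is allyl-stabilised by the propenyl group, and no stereocentre is touched.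

Compound list
1 | 2,4-dihydroxy-6-methylbenzaldehyde | O=Cc1c(C)cc(O)cc1O | starting material
2 | 4-[(tert-butyldimethylsilyl)oxy]-2-hydroxy-6-methylbenzaldehyde | O=Cc1c(C)cc(O[Si](C)(C)C(C)(C)C)cc1O | intermediate
3 | 4-[(tert-butyldimethylsilyl)oxy]-2-methoxy-6-methylbenzaldehyde | O=Cc1c(C)cc(O[Si](C)(C)C(C)(C)C)cc1OC | intermediate
4 | 4-[(tert-butyldimethylsilyl)oxy]-2-methoxy-6-methylbenzoic acid | OC(=O)c1c(C)cc(O[Si](C)(C)C(C)(C)C)cc1OC | intermediate
5 | benzyl (2S)-2-hydroxypropanoate (benzyl (S)-lactate) | C[C@H](O)C(=O)OCc1ccccc1 | starting material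
6 | benzyl (2R)-2-({4-[(tert-butyldimethylsilyl)oxy]-2-methoxy-6-methylbenzoyl}oxy)propanoate | C[C@@H](OC(=O)c1c(C)cc(O[Si](C)(C)C(C)(C)C)cc1OC)C(=O)OCc1ccccc1 | intermediate
7 | (2R)-2-({4-[(tert-butyldimethylsilyl)oxy]-2-methoxy-6-methylbenzoyl}oxy)propanoic acid | C[C@@H](OC(=O)c1c(C)cc(O[Si](C)(C)C(C)(C)C)cc1OC)C(=O)O | intermediate
8 | tert-butyldimethyl(vinyloxy)silane | C=CO[Si](C)(C)C(C)(C)C | starting material
9 | (2R)-2-({4-[(tert-butyldimethylsilyl)oxy]-2-methoxy-6-methylbenzoyl}oxy)propanoyl chloride | C[C@@H](OC(=O)c1c(C)cc(O[Si](C)(C)C(C)(C)C)cc1OC)C(=O)Cl | intermediate (not isolated)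
10 | 1-oxoprop-1-en-2-yl 4-[(tert-butyldimethylsilyl)oxy]-2-methoxy-6-methylbenzoate (aroyloxy(methyl)ketene) | CC(OC(=O)c1c(C)cc(O[Si](C)(C)C(C)(C)C)cc1OC)=C=O | intermediate (not isolated)
11 | 2-[(tert-butyldimethylsilyl)oxy]-1-methyl-4-oxocyclobutyl 4-[(tert-butyldimethylsilyl)oxy]-2-methoxy-6-methylbenzoate, mixture of the four stereoisomers | O=C1CC(O[Si](C)(C)C(C)(C)C)C1(C)OC(=O)c1c(C)cc(O[Si](C)(C)C(C)(C)C)cc1OC | intermediate
12 | (1R,2S)-2-[(tert-butyldimethylsilyl)oxy]-1-methyl-4-oxocyclobutyl 4-[(tert-butyldimethylsilyl)oxy]-2-methoxy-6-methylbenzoate, i.e. the (2R,3S)-cyclobutanone with silyloxy trans to aroyloxy | O=C1[C@](C)(OC(=O)c2c(C)cc(O[Si](C)(C)C(C)(C)C)cc2OC)[C@@H](O[Si](C)(C)C(C)(C)C)C1 | intermediate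
13 | 1,4-bis(trimethylsilyl)buta-1,3-diyne | C[Si](C)(C)C#CC#C[Si](C)(C)C | starting material
14 | lithium 4-(trimethylsilyl)buta-1,3-diyn-1-ide | [Li]C#CC#C[Si](C)(C)C | intermediate (not isolated)
15 | 5-(trimethylsilyl)penta-2,4-diyn-1-ol | C[Si](C)(C)C#CC#CCO | intermediate
16 | tert-butyldimethyl{[5-(trimethylsilyl)penta-2,4-diyn-1-yl]oxy}silane | C[Si](C)(C)C#CC#CCO[Si](C)(C)C(C)(C)C | intermediate
17 | (1R,6S)-6-[(tert-butyldimethylsilyl)oxy]-3-{[(tert-butyldimethylsilyl)oxy]methyl}-1-methyl-2-oxo-4-[(trimethylsilyl)ethynyl]cyclohex-3-en-1-yl 4-[(tert-butyldimethylsilyl)oxy]-2-methoxy-6-methylbenzoate | O=C1[C@](C)(OC(=O)c3c(C)cc(O[Si](C)(C)C(C)(C)C)cc3OC)[C@@H](O[Si](C)(C)C(C)(C)C)CC(C#C[Si](C)(C)C)=C1CO[Si](C)(C)C(C)(C)C | intermediate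
18 | (1R,6S)-6-[(tert-butyldimethylsilyl)oxy]-3-{[(tert-butyldimethylsilyl)oxy]methyl}-4-ethynyl-1-methyl-2-oxocyclohex-3-en-1-yl 4-hydroxy-2-methoxy-6-methylbenzoate | O=C1[C@](C)(OC(=O)c3c(C)cc(O)cc3OC)[C@@H](O[Si](C)(C)C(C)(C)C)CC(C#C)=C1CO[Si](C)(C)C(C)(C)C | intermediate
19 | (E)-1-bromoprop-1-ene | C/C=C/Br | starting material
20 | (1R,6S)-6-[(tert-butyldimethylsilyl)oxy]-3-{[(tert-butyldimethylsilyl)oxy]methyl}-1-methyl-2-oxo-4-[(3E)-pent-3-en-1-yn-1-yl]cyclohex-3-en-1-yl 4-hydroxy-2-methoxy-6-methylbenzoate | O=C1[C@](C)(OC(=O)c3c(C)cc(O)cc3OC)[C@@H](O[Si](C)(C)C(C)(C)C)CC(C#C/C=C/C)=C1CO[Si](C)(C)C(C)(C)C | intermediate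
21 | (1R,6S)-6-hydroxy-3-(hydroxymethyl)-1-methyl-2-oxo-4-[(3E)-pent-3-en-1-yn-1-yl]cyclohex-3-en-1-yl 4-hydroxy-2-methoxy-6-methylbenzoate | O=C1[C@](C)(OC(=O)c3c(C)cc(O)cc3OC)[C@@H](O)CC(C#C/C=C/C)=C1CO | intermediate
22 | (6S,7R)-6-hydroxy-7-methyl-8-oxo-3-[(1E)-prop-1-en-1-yl]-5,6,7,8-tetrahydro-1H-isochromen-7-yl 4-hydroxy-2-methoxy-6-methylbenzoate (CNP0187389.4) | C/C=C/C1=CC2=C(CO1)C(=O)[C@](C)(OC(=O)c1c(C)cc(O)cc1OC)[C@@H](O)C2 | target

Total step count: 14 (the chromatographic resolution counted as a step).
Longest linear sequence: 12 steps (1–7, then 10–14); the diyne branch is steps 8–9.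

Steps most likely to fail

Step 10. Nickel-catalysed oligomerisation or cyclotrimerisation of the diyne, or insertion of its outer triple bond, may outrun oxidative cyclisation at the hindered α-quaternary carbonyl. Once a nickelacycle forms, β-elimination of the C6 silyloxy group or insertion of nickel into the C7–O bond of the α-acyloxy ketone may consume 12. The fallback sets out from 12 and returns at 18. It replaces the diyne by a 1,3-enyne, which has one triple bond and the same conjugative regiocontrol, and builds the alkyne afterwards by one-carbon homologation; it answers failure on the alkyne side only. Sonogashira coupling of commercial tert-butyldimethyl(prop-2-yn-1-yloxy)silane with vinyl bromide (Pd(PPh3)4, CuI, Et3N, THF) gives tert-butyldimethyl(pent-4-en-2-yn-1-yloxy)silane F1. Its insertion into 12 under the conditions of step 10 should give the 4-ethenyl ring A enone F2 (ethenyl on C4a). Lemieux–Johnson cleavage (OsO4 cat., NaIO4, 2,6-lutidine, dioxane/H2O) of the unhindered terminal vinyl group, in preference to the tetrasubstituted enone alkene, gives the 4-formyl enone F3. Colvin homologation (LiC(N2)SiMe3 from Me3SiCHN2 and LDA, THF, −78 → 0 °C) gives the terminal alkyne F4, which still carries the aryl silyl ether. K2CO3/MeOH at 0 °C removes that ether and gives 18.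

Step 6. The acyloxy(methyl)ketene may dimerise or be intercepted by chloride or amine faster than it adds to the moderately nucleophilic silyl enol ether. Triethylammonium chloride may protodesilylate the enol ether at the temperature required, and the cycloaddition may favour the unwanted cis isomer. The fallback sets out from 9 and returns at 11. It exchanges the roles: the ketene becomes dichloroketene, the most reactive ketene toward silyl enol ethers, and the aroyloxy and methyl groups sit on the enol ether. Palladium-catalysed reduction of 9 with Bu3SnH (Pd(PPh3)4 cat., toluene, rt) gives (2R)-2-(ArCO-oxy)propanal F5. TBSOTf/Et3N (CH2Cl2, 0 °C) gives its silyl enol ether, 1-(TBS-oxy)prop-1-en-2-yl 4-(TBS-oxy)-2-methoxy-6-methylbenzoate F6 (E/Z mixture, E drawn). Dichloroketene from Cl3CCOCl and Zn–Cu couple (Et2O/DME, rt) should add with its carbonyl carbon to the aroyloxy-bearing alkene carbon, because the silyloxy group is the stronger donor. The addition is suprafacial, so the E isomer gives the trans-dioxygenated 2,2-dichloro-3-(TBS-oxy)-4-methyl-4-(ArCO-oxy)cyclobutanone F7. Zn/AcOH (rt), the usual route to 3-alkoxycyclobutanones, removes both chlorines and gives 11, which enters step 7.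

Step 11. In methanolic carbonate the liberated terminal ynenone may add methoxide at its alkyne terminus, and deprotonation at C5 may lead through the dienolate to loss of the C1 or C6 silyloxy group. The fallback goes from 17 directly to 20 and makes no compound outside the list (F0). It is a fluoride-triggered desilylative Sonogashira coupling in one pot (CsF, PdCl2(PPh3)2, CuI, Et3N, 19, THF/H2O, 40 °C, sealed). The alkyne is released slowly and captured at once as the copper acetylide, so the free ynenone never accumulates in a protic base. CsF also cleaves the phenolic silyl ether but not the alkyl TBS ethers, so the product is 20.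

Further compounds
F1 | step 10 | tert-butyldimethyl(pent-4-en-2-yn-1-yloxy)silane | C=CC#CCO[Si](C)(C)C(C)(C)C
F2 | step 10 | (1R,6S)-6-[(tert-butyldimethylsilyl)oxy]-3-{[(tert-butyldimethylsilyl)oxy]methyl}-4-ethenyl-1-methyl-2-oxocyclohex-3-en-1-yl 4-[(tert-butyldimethylsilyl)oxy]-2-methoxy-6-methylbenzoate | O=C1[C@](C)(OC(=O)c2c(C)cc(O[Si](C)(C)C(C)(C)C)cc2OC)[C@@H](O[Si](C)(C)C(C)(C)C)CC(C=C)=C1CO[Si](C)(C)C(C)(C)C
F3 | step 10 | (1R,6S)-6-[(tert-butyldimethylsilyl)oxy]-3-{[(tert-butyldimethylsilyl)oxy]methyl}-4-formyl-1-methyl-2-oxocyclohex-3-en-1-yl 4-[(tert-butyldimethylsilyl)oxy]-2-methoxy-6-methylbenzoate | O=C1[C@](C)(OC(=O)c2c(C)cc(O[Si](C)(C)C(C)(C)C)cc2OC)[C@@H](O[Si](C)(C)C(C)(C)C)CC(C=O)=C1CO[Si](C)(C)C(C)(C)C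
F4 | step 10 | (1R,6S)-6-[(tert-butyldimethylsilyl)oxy]-3-{[(tert-butyldimethylsilyl)oxy]methyl}-4-ethynyl-1-methyl-2-oxocyclohex-3-en-1-yl 4-[(tert-butyldimethylsilyl)oxy]-2-methoxy-6-methylbenzoate | O=C1[C@](C)(OC(=O)c2c(C)cc(O[Si](C)(C)C(C)(C)C)cc2OC)[C@@H](O[Si](C)(C)C(C)(C)C)CC(C#C)=C1CO[Si](C)(C)C(C)(C)C
F5 | step 6 | (2R)-2-({4-[(tert-butyldimethylsilyl)oxy]-2-methoxy-6-methylbenzoyl}oxy)propanal | C[C@@H](OC(=O)c1c(C)cc(O[Si](C)(C)C(C)(C)C)cc1OC)C=O
F6 | step 6 | (E)-1-[(tert-butyldimethylsilyl)oxy]prop-1-en-2-yl 4-[(tert-butyldimethylsilyl)oxy]-2-methoxy-6-methylbenzoate | C/C(OC(=O)c1c(C)cc(O[Si](C)(C)C(C)(C)C)cc1OC)=C\O[Si](C)(C)C(C)(C)C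
F7 | step 6 | 2-[(tert-butyldimethylsilyl)oxy]-3,3-dichloro-1-methyl-4-oxocyclobutyl 4-[(tert-butyldimethylsilyl)oxy]-2-methoxy-6-methylbenzoate, stereoisomer mixture | O=C1C(Cl)(Cl)C(O[Si](C)(C)C(C)(C)C)C1(C)OC(=O)c1c(C)cc(O[Si](C)(C)C(C)(C)C)cc1OC
F0 | step 11 | none | none
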